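X cannot take up more Q than was charged of it, and that can be counted before any flask is run.

| setting | dusk | midnight | summer | north-east | south-west | east |
|---|---|---|---|---|---|---|
| E | 0.13 M | 0.13 M | 0.13 M | 0.13 M | 0.13 M | 0.13 M (fed, over 6.0 min) |
| X | 0.26 M | 0.26 M | 0.26 M | 0.260 M | 0.260 M (fed, over 6.0 min) | 0.260 M |
| J | 0.195 M | 0.098 M | 0.15 M | 0.195 M | 0.195 M | 0.195 M |
| remark | run made earlier | run made earlier | run made earlier | everything together at the start | all else is in the flask from the start; the feed brings no volume worth counting | all else is in the flask from the start; the feed brings no volume worth counting |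
| time |  |  |  | 8.0 min | 8.0 min | 8.0 min |

- dusk (time / min: L / %, E / %): 0.250: 5.8, 91.9; 0.667: 16.7, 84.6; 1.33: 28.1, 72.2; 2.00: 35.1, 61.9; 3.00: 46.5, 55.5; 4.00: 52.9, 46.3; 5.00: 59.1, 39.1
- midnight (time / min: L / %, E / %): 0.833: 11.0, 88.5; 1.33: 13.9, 84.0; 2.00: 22.2, 79.3; 2.50: 24.9, 75.1; 4.00: 31.8, 67.1; 6.00: 41.1, 58.7; 10.0: 51.1, 49.5
- summer (time / min: L / %, E / %): 1.33: 21.4, 77.4; 3.00: 39.5, 59.6; 4.00: 43.9, 53.8; 6.00: 57.2, 42.4; 8.00: 63.8, 36.9; 10.0: 67.1, 33.5

(scatter of a reading: 1 percentage point)

- candidate steps: E + Z <-> Q + L; Z + Q <-> J; Q + X <-> G; Z <-> D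

- the flask that comes out highest in amount of L, in percent of the E charged, or "all alike" when all lie within 1.5 percentage points (north-east / south-west / east / all alike)
- L at the end, in percent of the E charged, north-east
- L at the end, in percent of the E charged, south-west
- L at the end, in percent of the E charged, east

With E and X held, dusk stands at L 35.1% after 2.00 min with J 0.195 M, and midnight at 22.2% after 2.00 min with J 0.098 M. So we read J as a store of Z bound to Q, opened when X takes the Q into G.

As fractions of the E charge, X is 200% and J is 150%. Taking J from X leaves 50.0%, the spare base: X charge minus J charge, over the E charge. Counting Q gives our rule: J plus Q minus X equals L minus the spare. Past that crossing, with L above the spare, J and Q together stand above the X left, by L minus the spare.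

Dusk, charged as north-east, has passed it, with L 59.1% at 5.00 min. In south-west, the X fed reaches the J charge at 4.50 min, and the spare, counted on the X fed so far, is below zero until then. East receives its E over 6.0 min. So we place north-east highest.

The forecast, from the same runs, says north-east, with 70% for north-east, 61% for south-west and 56% for east. Its ground past the spare is “Beyond that, each Q re-binds a Z”.

The flasks give 69.4%, 59.9% and 55.2% in that order, so north-east stands highest and the forecast held.

    E + Z ⇌ Q + L (K = 2.30, k = 0.0250 M⁻¹ s⁻¹)
    Z + Q ⇌ J, settled at all times (K = 170 M⁻¹)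
    Q + X ⇌ G, settled at all times (K = 8200 M⁻¹)
    Z ⇌ D (K = 6.50, k = 3.80 × 10⁻⁴ s⁻¹)

North-east ends at 8.00 min 19.4% past its spare, so J and Q together stand that far above the X left. South-west at 4.00 min, before its crossing, holds J 31.7% of own charge and L 30.3%, while north-east then holds 11.8% and 53.7%. A neighbour of north-east charged with X 0.065 M starts with a spare of −100%. X is its limiting reagent, and it ends with 0.31% of its X left, J 66.7% of own charge, Q 30.5% of the E charge and L 30.4%.

The numbers in the tables stem from a simulated flask with made-up constants; the scatter is artificial.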